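**Plan** (indenone numbering: C1 carbonyl, C2, C3, C3a, C4–C7, C7a)
1. Late cuts: the silyl group on the C4 carbinol comes off first. Then both azulene–core bonds (C2–C3' and C6–C3'') are cut at once, giving a 2,6-dibromoindenone plus guaiazulene. Then C2–Br and the C2=C3 unsaturation are removed, leading back to an indanone.
2. Core cut: in the five-membered ring (C1, C2, C3, C3a, C7a) the bond C1–C7a is opened and C1 is tied to the carbon of the C3-methyl group. This turns the 1-indanone into a 3-arylcyclobutanone, so the forward step expands a four-membered ring to a five-membered one.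
3. Enabling feature: C3 bears CH3 and lies beta to the C1 carbonyl, so CH3–C3–C2–C1(=O) is a latent cyclobutanone already attached to the benzene ring at C3a. C4 is substituted, so C7a–H is the only ortho C–H that can accept the acyl carbon.
4. Forward order: purchased 1,2,4,5-substituted benzene → iodide → silylated C4 carbinol → four-membered ring at C3a → expansion to the five-membered ring (which also makes the arene pentasubstituted) → C2=C3 and C2–Br → both azulenes → free carbinol.
5. Stereochemistry: the target has no stereocentre. C3 of the indanone forms racemic and becomes planar in step 7.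

Key step: step 6

Assumption: 1, 7 and 16 are taken as purchasable; 9 and 12 are racemic, and 14 is drawn as one enantiomer of the racemic trans-dibromide.

Step 1
Reactants: 1 methyl 2-amino-5-bromo-4-methylbenzoate
Product: 3 methyl 5-bromo-2-iodo-4-methylbenzoate, via arenediazonium tosylate 2 (not isolated)
Conditions: p-TsOH·H2O, NaNO2, KI, MeCN/H2O, 10 °C to rt
Reagents that add atoms: potassium iodide, [K+].[I-]
Why: Sandmeyer-type diazotisation–iodination, in which iodide reduces the diazonium ion so that no copper is needed, while ester, bromide and methyl group are untouched.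

Step 2
Reactants: 3 methyl 5-bromo-2-iodo-4-methylbenzoate
Product: 5 2-(5-bromo-2-iodo-4-methylphenyl)propan-2-ol, via methyl ketone 4 (not isolated)
Conditions: MeMgBr (3 equiv), THF, 0 °C to rt
Reagents that add atoms: methylmagnesium bromide, C[Mg]Br
Why: Twofold Grignard addition to the ester through the methyl ketone, which should outrun iodine–magnesium exchange at this temperature as it does with simpler 2-iodobenzoates.

Step 3
Reactants: 5 2-(5-bromo-2-iodo-4-methylphenyl)propan-2-ol
Product: 6 {[2-(5-bromo-2-iodo-4-methylphenyl)propan-2-yl]oxy}triethylsilane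
Conditions: TESOTf, 2,6-lutidine, CH2Cl2, 0 °C to rt
Reagents that add atoms: triethylsilyl trifluoromethanesulfonate, CC[Si](CC)(CC)OS(=O)(=O)C(F)(F)F
Why: Silylation of a hindered tertiary alcohol with a silyl triflate, needed because the free ortho carbinol would close onto C3 of the cyclobutenone of step 4 by oxa-Michael addition and would ionise in any acidic step.

Step 4
Reactants: 6 {[2-(5-bromo-2-iodo-4-methylphenyl)propan-2-yl]oxy}triethylsilane and 7 3-ethoxycyclobut-2-en-1-one
Product: 10 3-{4-bromo-5-methyl-2-[2-(triethylsilyloxy)propan-2-yl]phenyl}cyclobut-2-en-1-one, via arylmagnesium chloride 8 (not isolated), via tertiary cyclobutenol adduct 9 (not isolated)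
Conditions: i-PrMgCl·LiCl, THF, −20 °C; then 7, −40 to 0 °C; then 1 M aq HCl, 0 °C, short contact
Reagents that add atoms: none
Why: Iodine–magnesium exchange is far faster at the carbon–iodine than at the carbon–bromine bond, and 1,2-addition to the vinylogous ester followed by acid-induced loss of ethanol (Stork–Danheiser-type carbonyl transposition) places the aryl group at C3 of the enone.

Step 5
Reactants: 10 3-{4-bromo-5-methyl-2-[2-(triethylsilyloxy)propan-2-yl]phenyl}cyclobut-2-en-1-one
Product: 11 3-{4-bromo-5-methyl-2-[2-(triethylsilyloxy)propan-2-yl]phenyl}cyclobutan-1-one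
Conditions: H2 (1 atm), 10 % Pd/C, Ph2S (cat.), EtOAc, rt
Reagents that add atoms: none
Why: Heterogeneous hydrogenation over sulfide-poisoned palladium saturates the strained enone but not the aryl bromide, and it is needed because in 10 the aryl group and the acyl carbon are locked trans across the ring double bond and could never meet on one metal centre.

Step 6
Reactants: 11 3-{4-bromo-5-methyl-2-[2-(triethylsilyloxy)propan-2-yl]phenyl}cyclobutan-1-one
Product: 12 rac-6-bromo-3,7-dimethyl-4-[2-(triethylsilyloxy)propan-2-yl]-2,3-dihydro-1H-inden-1-one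
Conditions: [Rh(cod)OH]2 (5 mol %), IMes (12 mol %), m-xylene, 140 °C, sealed tube, Ar
Reagents that add atoms: none
Why: Monovalent rhodium inserts oxidatively into one of the two equivalent acyl–CH2 bonds of the strained ketone to give a rhodacyclopentanone; its Rh–CH2 arm then trades places with the C7a–H bond of the C3-aryl group (C–H oxidative addition or sigma-bond metathesis, then C–H reductive elimination), so that the former ring CH2 becomes the C3 methyl group and a six-membered acyl(aryl)rhodacycle results. Reductive elimination of the acyl and aryl ligands forms C1–C7a and closes the five-membered ring C1–C2–C3–C3a–C7a, so the closure is a C(acyl)–C(aryl) reductive elimination out of a six-membered metallacycle and the net change is an isomerisation in which the four-membered ring gives one carbon to a methyl group and takes in the two arene carbons. The closest known reaction type is the rhodium-catalysed intramolecular C–C/C–H bond metathesis of 3-arylcyclobutanones to 1-indanones, with the reorganisation of 3-arylcyclopentanones to 1-tetralones as its next homologue. C3 becomes a stereocentre through the choice between enantiotopic C–C bonds under an achiral catalyst, so 12 is racemic, which is harmless because step 7 makes C3 planar. Site selectivity is built into 11, since C4 carries the silyloxyisopropyl group, C7a–H is the only ortho C–H, and the bulk at C4 turns that C–H towards the four-membered ring. Chemoselectivity rests on the neutral medium (a Friedel–Crafts closure would ionise the tertiary benzylic ether), on the inertness of the aryl bromide towards monovalent rhodium, and on a closed vessel with a strong donor ligand to hold back decarbonylation.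

Step 7
Reactants: 12 rac-6-bromo-3,7-dimethyl-4-[2-(triethylsilyloxy)propan-2-yl]-2,3-dihydro-1H-inden-1-one
Product: 13 6-bromo-3,7-dimethyl-4-[2-(triethylsilyloxy)propan-2-yl]-1H-inden-1-one
Conditions: IBX (2 equiv), DMSO/fluorobenzene, 75 °C
Reagents that add atoms: none
Why: IBX dehydrogenation of a ketone through its enol, which removes H2 from C2/C3, erases the C3 stereocentre and leaves silyl ether and bromide alone.

Step 8
Reactants: 13 6-bromo-3,7-dimethyl-4-[2-(triethylsilyloxy)propan-2-yl]-1H-inden-1-one
Product: 15 2,6-dibromo-3,7-dimethyl-4-[2-(triethylsilyloxy)propan-2-yl]-1H-inden-1-one, via trans-2,3-dibromide 14 (not isolated)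
Conditions: Br2 (1.05 equiv), CH2Cl2, −20 to 0 °C; then Et3N, 0 °C to rt
Reagents that add atoms: bromine, BrBr
Why: Bromine addition to C2=C3 followed by E1cB loss of HBr (acidic C2–H, tertiary benzylic C3–Br) is the standard alpha-bromination of an enone, and triethylamine keeps the medium free of acid.

Step 9
Reactants: 15 2,6-dibromo-3,7-dimethyl-4-[2-(triethylsilyloxy)propan-2-yl]-1H-inden-1-one and 16 guaiazulene (2.6 equiv)
Product: 21 2,6-bis(guaiazulen-3-yl)-3,7-dimethyl-4-[2-(triethylsilyloxy)propan-2-yl]-1H-inden-1-one, via 3-iodoguaiazulene 17 (not isolated), via guaiazulen-3-yllithium 18 (not isolated), via guaiazulen-3-ylzinc chloride 19 (not isolated), via C2-monocoupled bromide 20 (not isolated)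
Conditions: 16, NIS, CH2Cl2/hexane, −30 °C, cold filtration through basic alumina into THF; n-BuLi, −100 °C; ZnCl2, to 0 °C; then 15, Pd2(dba)3 (2.5 mol %), SPhos (10 mol %), THF, 50 °C
Reagents that add atoms: none
Why: Electrophilic iodination takes the most nucleophilic free position C3 of guaiazulene, iodine–lithium exchange and transmetalation give a mild arylzinc that tolerates the ketone, and a twofold Negishi coupling with a bulky biarylphosphine joins it first to the activated C2–Br and then to the hindered C6–Br.

Step 10
Reactants: 21 2,6-bis(guaiazulen-3-yl)-3,7-dimethyl-4-[2-(triethylsilyloxy)propan-2-yl]-1H-inden-1-one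
Product: 22 2,6-bis(guaiazulen-3-yl)-4-(2-hydroxypropan-2-yl)-3,7-dimethyl-1H-inden-1-one (target)
Conditions: TBAF, THF, 0 °C to rt
Reagents that add atoms: none
Why: Fluoride-induced cleavage of the triethylsilyl ether, after which the liberated tertiary alcohol should not add to C3 because that would build a strained peri-fused ether.

**Compound list** (guaiazulen-3-yl = 3,8-dimethyl-5-isopropylazulen-1-yl)
1 | methyl 2-amino-5-bromo-4-methylbenzoate | COC(=O)c1cc(Br)c(C)cc1N | starting material
2 | 4-bromo-2-(methoxycarbonyl)-5-methylbenzenediazonium tosylate | COC(=O)c1cc(Br)c(C)cc1[N+]#N.Cc1ccc(S(=O)(=O)[O-])cc1 | intermediate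
3 | methyl 5-bromo-2-iodo-4-methylbenzoate | COC(=O)c1cc(Br)c(C)cc1I | intermediate
4 | 1-(5-bromo-2-iodo-4-methylphenyl)ethan-1-one | CC(=O)c1cc(Br)c(C)cc1I | intermediate
5 | 2-(5-bromo-2-iodo-4-methylphenyl)propan-2-ol | CC(C)(O)c1cc(Br)c(C)cc1I | intermediate
6 | {[2-(5-bromo-2-iodo-4-methylphenyl)propan-2-yl]oxy}triethylsilane | CC[Si](CC)(CC)OC(C)(C)c1cc(Br)c(C)cc1I | intermediate
7 | 3-ethoxycyclobut-2-en-1-one | CCOC1=CC(=O)C1 | starting material
8 | {4-bromo-5-methyl-2-[2-(triethylsilyloxy)propan-2-yl]phenyl}magnesium chloride | CC[Si](CC)(CC)OC(C)(C)c1cc(Br)c(C)cc1[Mg]Cl | intermediate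
9 | rac-1-{4-bromo-5-methyl-2-[2-(triethylsilyloxy)propan-2-yl]phenyl}-3-ethoxycyclobut-2-en-1-ol (formed as its magnesium alkoxide) | CCOC1=CC(O)(c2cc(C)c(Br)cc2C(C)(C)O[Si](CC)(CC)CC)C1 | intermediate
10 | 3-{4-bromo-5-methyl-2-[2-(triethylsilyloxy)propan-2-yl]phenyl}cyclobut-2-en-1-one | O=C1C=C(c2cc(C)c(Br)cc2C(C)(C)O[Si](CC)(CC)CC)C1 | intermediate
11 | 3-{4-bromo-5-methyl-2-[2-(triethylsilyloxy)propan-2-yl]phenyl}cyclobutan-1-one | O=C1CC(c2cc(C)c(Br)cc2C(C)(C)O[Si](CC)(CC)CC)C1 | intermediate
12 | rac-6-bromo-3,7-dimethyl-4-[2-(triethylsilyloxy)propan-2-yl]-2,3-dihydro-1H-inden-1-one | CC1CC(=O)c2c(C)c(Br)cc(C(C)(C)O[Si](CC)(CC)CC)c21 | intermediate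
13 | 6-bromo-3,7-dimethyl-4-[2-(triethylsilyloxy)propan-2-yl]-1H-inden-1-one | CC1=CC(=O)c2c(C)c(Br)cc(C(C)(C)O[Si](CC)(CC)CC)c21 | intermediate
14 | rac-trans-2,3,6-tribromo-3,7-dimethyl-4-[2-(triethylsilyloxy)propan-2-yl]-2,3-dihydro-1H-inden-1-one | C[C@@]1(Br)[C@@H](Br)C(=O)c2c(C)c(Br)cc(C(C)(C)O[Si](CC)(CC)CC)c21 | intermediate
15 | 2,6-dibromo-3,7-dimethyl-4-[2-(triethylsilyloxy)propan-2-yl]-1H-inden-1-one | CC1=C(Br)C(=O)c2c(C)c(Br)cc(C(C)(C)O[Si](CC)(CC)CC)c21 | intermediate
16 | guaiazulene (7-isopropyl-1,4-dimethylazulene) | c1cc(C)c2cc(C(C)C)ccc(C)c1-2 | starting material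
17 | 3-iodoguaiazulene | Ic1cc(C)c2cc(C(C)C)ccc(C)c1-2 | intermediate
18 | guaiazulen-3-yllithium | [Li]c1cc(C)c2cc(C(C)C)ccc(C)c1-2 | intermediate
19 | guaiazulen-3-ylzinc chloride | Cl[Zn]c1cc(C)c2cc(C(C)C)ccc(C)c1-2 | intermediate
20 | 6-bromo-2-(guaiazulen-3-yl)-3,7-dimethyl-4-[2-(triethylsilyloxy)propan-2-yl]-1H-inden-1-one | CC1=C(c2cc(C)c3cc(C(C)C)ccc(C)c2-3)C(=O)c2c(C)c(Br)cc(C(C)(C)O[Si](CC)(CC)CC)c21 | intermediate
21 | 2,6-bis(guaiazulen-3-yl)-3,7-dimethyl-4-[2-(triethylsilyloxy)propan-2-yl]-1H-inden-1-one | CC1=C(c2cc(C)c3cc(C(C)C)ccc(C)c2-3)C(=O)c2c(C)c(-c3cc(C)c4cc(C(C)C)ccc(C)c3-4)cc(C(C)(C)O[Si](CC)(CC)CC)c21 | intermediate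
22 | 2,6-bis(guaiazulen-3-yl)-4-(2-hydroxypropan-2-yl)-3,7-dimethyl-1H-inden-1-one | CC1=C(c2cc(C)c3cc(C(C)C)ccc(C)c2-3)C(=O)c2c(C)c(-c3cc(C)c4cc(C(C)C)ccc(C)c3-4)cc(C(C)(C)O)c21 | target

Total step count: 10. Longest linear sequence: 10 steps (1 to 22); guaiazulene enters in step 9.

**Steps most likely to fail**

Step 6. The metallacycle may lose carbon monoxide faster than it exchanges its CH2 arm for the C7a–H bond, which is flanked by the C7 methyl group. Alternatively, the C–C insertion may simply reverse. The fallback sets out from 11 and comes back at 12.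
- 11 is condensed with 2-amino-3-methylpyridine (Ti(OEt)4, toluene) to the N-(3-methylpyridin-2-yl) ketimine of the cyclobutanone F1.
- The pyridine nitrogen acts as a temporary directing group and delivers monovalent rhodium ([Rh(C2H4)2Cl]2, IMes, 1,4-dioxane, 140 °C) to the imidoyl–CH2 bond.
- An imine cannot extrude carbon monoxide, so the same C–C/C–H exchange should give the ketimine of the indanone F2. Wet silica gel hydrolyses it to 12.

Step 9. The iodide and the lithio species may decay before transmetalation, and the coupling may stall after the first event at the hindered C6 position. The fallback sets out from 15 and 16 and comes back at 21. It drops the preformed organometallic altogether: palladium-catalysed direct C–H arylation of guaiazulene (Pd(OAc)2, KOAc, DMAc, 120–150 °C). The organopalladium species formed from each carbon–bromine bond attacks the nucleophilic C3 position of the azulene, passing through 20.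

Step 7. Possible failures are oxidation at a benzylic methyl group and self-addition of the C2-unsubstituted indenone at the reaction temperature. The fallback sets out from 12 and comes back at 13. Soft enolisation (TMSOTf, Et3N, CH2Cl2, 0 °C) gives the trimethylsilyl enol ether of the indanone F3. A Saegusa–Ito oxidation with divalent palladium (Pd(OAc)2, MeCN, rt) then dehydrosilylates it at room temperature, and the product goes directly into step 8.

Further compounds
F1 | step 6 | N-(3-methylpyridin-2-yl) ketimine of cyclobutanone 11 | Cc1cccnc1N=C1CC(c2cc(C)c(Br)cc2C(C)(C)O[Si](CC)(CC)CC)C1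
F2 | step 6 | N-(3-methylpyridin-2-yl) ketimine of indanone 12 (racemic) | CC1CC(=Nc2ncccc2C)c2c(C)c(Br)cc(C(C)(C)O[Si](CC)(CC)CC)c21
F0 | step 9 | none | none
F3 | step 7 | trimethylsilyl enol ether of indanone 12 (racemic) | CC1C=C(O[Si](C)(C)C)c2c(C)c(Br)cc(C(C)(C)O[Si](CC)(CC)CC)c21
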